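## Retrosynthetic overview

1. The tetrahydrofuran is closed last (C7–O9′ bond) by acid-triggered quinone-methide/benzylic-cation cycloetherification of tetraol 14; this sets C7 (2,3-trans).
2. The C7–C8 bond comes from a trans-selective aldol of (R)-β-veratryl-γ-butyrolactone 10 with vanillin isobutyrate 11 (sets C8); LiAlH4 then opens the lactone and removes the phenol ester in the same operation.
3. Lactone 10 comes from ozonolysis/reduction/lactonisation of the γ,δ-unsaturated ester 7.
4. The C8–C8′ bond and the C8′ stereocentre come from a Johnson–Claisen [3,3] rearrangement of allylic alcohol 3, with 1,3-chirality transfer from the bought carbinol centre of (R)-but-3-en-2-ol (later lost as ethanol).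
5. Ring order: temporary γ-lactone first, tetrahydrofuran last. Target configuration: (2S,3R,4R), i.e. 2,3-trans-3,4-cis.

Assumption: (R)-but-3-en-2-ol (≥98% ee), methyl eugenol, triethyl orthoacetate and vanillin isobutyrate are taken as commercial; lignan numbering (C7–C9 for the guaiacyl half, C7′–C9′ for the veratryl half) is used in the comments.

## Route

Step 1
Reactants: 1 (R)-but-3-en-2-ol; 2 methyl eugenol (4-allyl-1,2-dimethoxybenzene)
Product: 3 (R,E)-5-(3,4-dimethoxyphenyl)pent-3-en-2-ol
Conditions: Grubbs II (3 mol %), 1,4-benzoquinone (10 mol %), CH2Cl2, 40 °C; minor Z-isomer removed on AgNO3–silica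
Reagents that add atoms: none
Why: Olefin cross-metathesis of a fast-dimerising allylarene with a slow-dimerising secondary allylic alcohol gives the E-disubstituted alkene selectively (benzoquinone suppresses Ru–H isomerisation), and the bought carbinol stereocentre is not touched.

Step 2
Reactants: 3 (R,E)-5-(3,4-dimethoxyphenyl)pent-3-en-2-ol; 4 triethyl orthoacetate
Product: 7 ethyl (R,E)-3-(3,4-dimethoxybenzyl)hex-4-enoate, via mixed orthoester 5 (not isolated), via ketene acetal 6 (not isolated)
Conditions: MeC(OEt)3 (6 equiv), EtCO2H (10 mol %), 140 °C, EtOH distilled off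
Reagents that add atoms: none
Why: The Johnson–Claisen [3,3]-sigmatropic rearrangement runs through a chair transition state with the carbinol methyl equatorial, so the C–O chirality is passed suprafacially to the new C8–C8′ bond, giving the (R) centre and an E-propenyl group.

Step 3
Reactants: 7 ethyl (R,E)-3-(3,4-dimethoxybenzyl)hex-4-enoate
Product: 10 (R)-4-(3,4-dimethoxybenzyl)dihydrofuran-2(3H)-one, via ozonide 8 (not isolated), via hydroxy ester 9 (not isolated)
Conditions: O3, CH2Cl2, −78 °C (Sudan Red 7B end-point); then NaBH4, MeOH, −78 → 0 °C; then 1 M HCl, rt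
Reagents that add atoms: ozone, O=[O+][O-]
Why: Ozonolysis cleaves the alkene far faster than the veratryl ring at −78 °C, borohydride reduces the ozonide to the primary alcohol, and acid closes the γ-lactone without touching the stereocentre.

Step 4
Reactants: 10 (R)-4-(3,4-dimethoxybenzyl)dihydrofuran-2(3H)-one; 11 vanillin isobutyrate (4-formyl-2-methoxyphenyl 2-methylpropanoate)
Product: 13 (3S,4R)-4-(3,4-dimethoxybenzyl)-3-[hydroxy(4-isobutyryloxy-3-methoxyphenyl)methyl]dihydrofuran-2(3H)-one (both carbinol epimers), via lithium enolate 12 (not isolated)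
Conditions: LiHMDS (1.05 equiv), THF, −78 °C; then 11 (1.1 equiv), −78 °C, 30 min; sat. NH4Cl
Reagents that add atoms: none
Why: In this lithium-enolate aldol addition the aldehyde adds anti to the β-benzyl group (3,4-trans, sets C8); the aldehyde is much more electrophilic than the hindered aryl ester, any O-to-O acyl migration is erased in step 5, and the C7 epimer mixture is erased in step 6.

Step 5
Reactants: 13 aldol adduct (both carbinol epimers)
Product: 14 (2R,3R)-2-(3,4-dimethoxybenzyl)-3-[hydroxy(4-hydroxy-3-methoxyphenyl)methyl]butane-1,4-diol (both carbinol epimers)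
Conditions: LiAlH4 (4 equiv), THF, 0 °C → rt; Rochelle salt work-up
Reagents that add atoms: none
Why: Hydride reduction opens the lactone to the 1,4-diol and cleaves the aryl isobutyrate in the same pot, so the phenol is freed without a separate deprotection and no stereocentre is touched.

Step 6
Reactants: 14 tetraol (both carbinol epimers)
Product: 16 4′-O-methyllariciresinol [(2S,3R,4R)-4-(3,4-dimethoxybenzyl)-2-(4-hydroxy-3-methoxyphenyl)tetrahydrofuran-3-yl]methanol, via quinone methide 15 (not isolated)
Conditions: TsOH·H2O (10 mol %), CH2Cl2–THF (5:1), 0 °C → rt, about 1 h; NaHCO3 quench at full conversion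
Reagents that add atoms: none
Why: Acid-catalysed loss of water from the p-hydroxybenzylic alcohol gives the cation/quinone methide, which the 9′-OH traps by 5-exo SN1 cycloetherification (the 9-OH could only form an oxetane) on the face anti to the C8 CH2OH group, so both C7 epimers converge on the 2,3-trans ring.

## Compound list

1 | (R)-but-3-en-2-ol | C[C@@H](O)C=C | starting material
2 | methyl eugenol (4-allyl-1,2-dimethoxybenzene) | C=CCc1ccc(OC)c(OC)c1 | starting material
3 | (R,E)-5-(3,4-dimethoxyphenyl)pent-3-en-2-ol | C[C@@H](O)/C=C/Cc1ccc(OC)c(OC)c1 | intermediate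
4 | triethyl orthoacetate | CCOC(C)(OCC)OCC | starting material
5 | mixed orthoester, (R,E)-4-[4-(1,1-diethoxyethoxy)pent-2-en-1-yl]-1,2-dimethoxybenzene | CCOC(C)(OCC)O[C@H](C)/C=C/Cc1ccc(OC)c(OC)c1 | intermediate (not isolated)
6 | ketene acetal, (R,E)-4-{4-[(1-ethoxyvinyl)oxy]pent-2-en-1-yl}-1,2-dimethoxybenzene | C=C(OCC)O[C@H](C)/C=C/Cc1ccc(OC)c(OC)c1 | intermediate (not isolated)
7 | ethyl (R,E)-3-(3,4-dimethoxybenzyl)hex-4-enoate | CCOC(=O)C[C@@H](Cc1ccc(OC)c(OC)c1)/C=C/C | intermediate
8 | ozonide, ethyl (3R)-4-(3,4-dimethoxyphenyl)-3-(5-methyl-1,2,4-trioxolan-3-yl)butanoate (ring carbons unassigned) | CCOC(=O)C[C@@H](Cc1ccc(OC)c(OC)c1)C2OOC(C)O2 | intermediate (not isolated)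
9 | ethyl (R)-3-(3,4-dimethoxybenzyl)-4-hydroxybutanoate | CCOC(=O)C[C@@H](Cc1ccc(OC)c(OC)c1)CO | intermediate (not isolated)
10 | (R)-4-(3,4-dimethoxybenzyl)dihydrofuran-2(3H)-one | O=C1OC[C@H](Cc2ccc(OC)c(OC)c2)C1 | intermediate
11 | vanillin isobutyrate (4-formyl-2-methoxyphenyl 2-methylpropanoate) | CC(C)C(=O)Oc1ccc(C=O)cc1OC | starting material
12 | lithium (R)-4-(3,4-dimethoxybenzyl)-4,5-dihydrofuran-2-olate | [Li+].[O-]C1=C[C@@H](Cc2ccc(OC)c(OC)c2)CO1 | intermediate (not isolated)
13 | (3S,4R)-4-(3,4-dimethoxybenzyl)-3-[hydroxy(4-isobutyryloxy-3-methoxyphenyl)methyl]dihydrofuran-2(3H)-one, carbinol epimers | O=C1OC[C@H](Cc2ccc(OC)c(OC)c2)[C@H]1C(O)c3ccc(OC(=O)C(C)C)c(OC)c3 | intermediate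
14 | (2R,3R)-2-(3,4-dimethoxybenzyl)-3-[hydroxy(4-hydroxy-3-methoxyphenyl)methyl]butane-1,4-diol, carbinol epimers | OC[C@H](Cc1ccc(OC)c(OC)c1)[C@H](CO)C(O)c2ccc(O)c(OC)c2 | intermediate
15 | p-quinone methide, 4-[4-(3,4-dimethoxyphenyl)-2,3-bis(hydroxymethyl)butylidene]-2-methoxycyclohexa-2,5-dien-1-one (C8/C8′ as in 14) | COC1=CC(=C[C@@H](CO)[C@H](CO)Cc2ccc(OC)c(OC)c2)C=CC1=O | intermediate (not isolated)
16 | 4′-O-methyllariciresinol, [(2S,3R,4R)-4-(3,4-dimethoxybenzyl)-2-(4-hydroxy-3-methoxyphenyl)tetrahydrofuran-3-yl]methanol | COc1cc([C@H]2OC[C@H](Cc3ccc(OC)c(OC)c3)[C@@H]2CO)ccc1O | target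

## Step count

Total steps: 6. Longest linear sequence: 6 (1 → 3 → 7 → 10 → 13 → 14 → 16).

## Steps most likely to fail, with fallbacks

Step 1 (cross-metathesis). Any Z-3 rearranges in step 2 to the enantiomeric ester, so the E-purity of 3 caps the ee of everything after it; Ru–H isomerisation of 2 or 1 is the other risk. The fallback makes the alkene by alkyne reduction instead of metathesis. It sets out at the very start, with commercial (R)-but-3-yn-2-ol in place of compound 1 and 3,4-dimethoxybenzyl bromide in place of compound 2, and it comes back to the route at compound 3. The bis-magnesium salt of the alkynol (EtMgBr 2.1 equiv, THF) is benzylated at carbon under CuBr·SMe2 catalysis to give (R)-5-(3,4-dimethoxyphenyl)pent-3-yn-2-ol F1. Red-Al (THF, 0 °C → rt) then trans-hydroaluminates the propargylic alcohol and gives 3 as the E-isomer only. This costs one extra step.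

Step 4 (aldol with an aldehyde that carries an aryl ester). The enolate or the aldolate may attack the isobutyrate, or conversion may be poor through retro-aldol. The fallback replaces the basic lithium aldol by a Lewis-acid Mukaiyama aldol. It sets out from compound 10 and comes back at compound 13. Lactone 10 is silylated (LDA, TMSCl, THF, −78 °C) to the silyl ketene acetal (R)-{[4-(3,4-dimethoxybenzyl)-4,5-dihydrofuran-2-yl]oxy}trimethylsilane F2. F2 adds to 11 with BF3·OEt2 in CH2Cl2 at −78 °C, again anti to the benzyl group, and aqueous work-up removes silicon to give 13.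

Step 6 (acid cycloetherification). Under acid the cation can instead be captured by the veratryl ring (Friedel–Crafts) to give the aryltetralin, or some 2,3-cis ether can form; a short reaction time and early quench are the first defence. The fallback generates the same quinone methide oxidatively under neutral conditions from a 7-deoxy precursor. It sets out from compound 10 and comes back at quinone methide 15, and so at 16. The enolate of 10 (LiHMDS, THF, −78 °C) is alkylated trans with 4-(benzyloxy)-3-methoxybenzyl bromide to give (3R,4R)-3-[4-(benzyloxy)-3-methoxybenzyl]-4-(3,4-dimethoxybenzyl)dihydrofuran-2(3H)-one F3. LiAlH4 gives (2R,3R)-2-[4-(benzyloxy)-3-methoxybenzyl]-3-(3,4-dimethoxybenzyl)butane-1,4-diol F4. Hydrogenolysis (H2, Pd/C, EtOAc) gives (2R,3R)-2-(3,4-dimethoxybenzyl)-3-(4-hydroxy-3-methoxybenzyl)butane-1,4-diol F5. DDQ (1.0 equiv, dioxane, rt) dehydrogenates the p-hydroxybenzyl position of F5 to 15, which closes to 16 without acid.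

## Further compounds

F1 | step 1 | (R)-5-(3,4-dimethoxyphenyl)pent-3-yn-2-ol | C[C@@H](O)C#CCc1ccc(OC)c(OC)c1
F2 | step 4 | (R)-{[4-(3,4-dimethoxybenzyl)-4,5-dihydrofuran-2-yl]oxy}trimethylsilane | C[Si](C)(C)OC1=C[C@@H](Cc2ccc(OC)c(OC)c2)CO1
F3 | step 6 | (3R,4R)-3-[4-(benzyloxy)-3-methoxybenzyl]-4-(3,4-dimethoxybenzyl)dihydrofuran-2(3H)-one | O=C1OC[C@H](Cc2ccc(OC)c(OC)c2)[C@H]1Cc3ccc(OCc4ccccc4)c(OC)c3
F4 | step 6 | (2R,3R)-2-[4-(benzyloxy)-3-methoxybenzyl]-3-(3,4-dimethoxybenzyl)butane-1,4-diol | OC[C@H](Cc1ccc(OC)c(OC)c1)[C@H](CO)Cc2ccc(OCc3ccccc3)c(OC)c2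
F5 | step 6 | (2R,3R)-2-(3,4-dimethoxybenzyl)-3-(4-hydroxy-3-methoxybenzyl)butane-1,4-diol | OC[C@H](Cc1ccc(OC)c(OC)c1)[C@H](CO)Cc2ccc(O)c(OC)c2
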